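Read at 4.0 d, this flask stands later than its last autumn reading at 12.0 h, so two questions come up: where does it stop, and has it arrived?

| flask | substrate | coupling partner | remark | time |
|---|---|---|---|---|
| autumn | 0.10 M (in portions, 2) | 1 equiv | the very flask that is asked about, followed so far; portions every 1.5 min |  |
| spring | 0.10 M (in portions, 2) | 0.50 equiv | run made earlier; portions every 1.5 min |  |
| flask | 0.10 M (in portions, 2) | 1.00 equiv | the portions of substrate follow each other after 1.5 min, the first at the start | 4.0 d |

| run | time / h | substrate / % | target / % |
|---|---|---|---|
| autumn | 1.00 | 28.0 | 3.7 |
| autumn | 1.50 | 21.5 | 5.1 |
| autumn | 2.50 | 15.7 | 7.2 |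
| autumn | 4.00 | 12.1 | 8.1 |
| autumn | 8.00 | 9.4 | 9.1 |
| autumn | 12.0 | 9.1 | 9.1 |
| spring | 2.50 | 51.8 | 1.6 |
| spring | 8.00 | 51.6 | 1.4 |
| spring | 15.0 | 51.5 | 1.2 |
| spring | 20.0 | 51.0 | 1.3 |
| spring | 30.0 | 51.9 | 1.7 |
| spring | 40.0 | 51.3 | 1.3 |

(standard deviation of a reading: 0.3 percentage points)

- which holds at 4.0 d: what has brought the reaction to rest, or that it has not come to rest (all of the substrate has reacted / the coupling partner has run out first / it is still moving)
- share of the substrate used up at 4.0 d
- target at 4.0 d, in percent of the substrate charged

- the reaction counts as stopped when no species that holds the substrate changes by six tenths of a point or more over the second half of the time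

Has the autumn run, which is this flask followed so far, come to rest? Between 8.00 h and 12.0 h its substrate moves 0.3 percentage points and its target stands at 9.1%, so I read it as at rest.

What stopped it, with 9.1% of substrate still there? Take the fraction of substrate used, add the fraction standing as target, and divide by the equivalents of coupling partner charged. The last autumn reading gives 1.00, and this partner tally is my reckoning. A tally of 1.00 reads as a coupling partner wholly taken up, which makes it the limiting reagent.

Why count the target at all? Without it the gap in the autumn balance is 9.1%, larger than the scatter of 0.3 points.

Is one run enough? The spring run, with a different charge of coupling partner, gives 1.00 at 40.0 h.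

Could a flask at rest creep on? Spring substrate reads 51.8% at 2.50 h and 51.3% at 40.0 h, which is flat within the scatter. I therefore commit to the autumn plateau, 90.9% used and 9.1% target.

The forecast gives the same: the coupling partner has run out first, 90.9% used and 9.1% target. Its ground for the long time is this: “The spring plateau shows no slow drift afterwards”.

In the flask at 4.0 d, the coupling partner has run out first, with 0% of it left, 90.7% of the substrate used and 9.33% target.

    coupling partner + intermediate → target (k = 0.00280 /M/s)
    substrate + coupling partner → intermediate (k = 0.00180 /M/s)
    substrate + coupling partner → side product (k = 0.00580 /M/s)

In this scheme a substrate used takes one coupling partner and a target takes a second, which is what the tally counts. On this flask, the tally times the charge, less the target, gives 90.7% used. The neighbouring flask with 0.400 equiv of coupling partner takes the same reckoning: the tally gives 40.0% for used plus target, and its target of 0.863% leaves 39.1% used. That neighbouring flask stands at 39.1% used, with 0% of its coupling partner left.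

Readings and results are calculated with constants of no real substance; the scatter is artificial.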